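**Remark on the chemistry (assumptions).** The target is taken as the M-configured atropisomer at the C7–C1' axis, the mirror image of P-configured dioncophylleine A. The SMILES notation does not encode this axis, so racemate and single atropisomers share one string. The chiral-phase separation is counted as a step. Atom mapping of the coupling partners onto the target: C5, C6, C8 and C1 of iodide 4 are C1', C2', C4' and C5'; C7 of boronate 10 is C7. No structural correction was needed.

## Structural features

The target is built from two bicyclic aromatic units: a 1,3-dimethylisoquinolin-8-ol (pyridine ring A fused to benzo ring B) and a 4-methoxy-2-methylnaphthalen-5-ol (substituted ring C fused to phenolic ring D). They are joined by one bond between C7 of ring B and C1' of ring C. There is no stereocentre. The only stereogenic element is the C7–C1' axis, flanked by the C8 hydroxyl on one side and by the C2' methyl and the ring fusion C8a' (with its peri C8'–H) on the other, so one atropisomer must be delivered. The fragile groups are the two phenols (the peri-dioxygenated C/D system is electron-rich and oxidisable), the basic, alkylatable nitrogen of ring A, and the single methyl ether at C4', which must stay distinct from the C5' hydroxyl. The real difficulty is twofold: a biaryl bond with three ortho substituents, and a naphthalene carrying methyl, methoxy and hydroxyl at C2', C4' and C5' without a long construction of ring C. The key step exploits the position of C1' between a C–H carbon (C2') and the ring fusion C8a'. A 1-iodonaphthalene is an aryl iodide with one blocked and one free ortho position, which is the pattern on which palladium/norbornene catalysis alkylates the ortho carbon and then substitutes the ipso carbon. It also exploits the para relation of C1' to the C4' methoxy group, which lets iodine enter by electrophilic substitution of a differentiated naphthalene-1,8-diol.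

## Logic of the disconnections

**15 to 14.** No bond is cut. The axis is formed without a chiral influence, so 15 is traced to racemic 14 and a separation on a chiral phase. The gain is freedom to choose the most robust coupling. The demand is that the axis does not rotate at room temperature and that a chiral phase discriminates the two forms.

**14 to 13 to 12.** The O–CH2Ph bond at O8 and the O–S bond at O5' are cut. Both phenols must be masked while a methylating agent and palladium are present. The two masks differ because the sulfonate has a second task earlier (see 4). The demand is that each is removed without touching the C4' methyl ether: base for the sulfonate first, while only one phenol is exposed, and neutral hydrogenolysis last.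

**12 to 4 + 11 + 10.** The C1'–C7 axis bond and the C2'–CH3 bond are cut together. The methyl group that makes the biaryl coupling hard is then delivered in the same operation that forms the axis, and the naphthalene partner 4 needs no carbon substituent at all. The forward step must methylate before it arylates, must touch only the one ortho C–H, and must tolerate the aryl sulfonate, the benzyl ether and the ring-A nitrogen.

**4 to 3 to 2 to 1.** The C–I bond at the future C1', the O–S bond and the O–CH3 bond are cut. The two rings of symmetric 1 are differentiated electronically: a donor (methoxy) on ring C directs iodine para to itself, and an acceptor (sulfonate) on ring D switches that ring off. The demands are clean mono-alkylation of 1 and para selectivity in the iodination of 3.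

**10 to 9, and 9 to 7 + 8.** The C7–B bond is cut back to a C7–Br bond, then ring A is opened at N2–C3 and C4–C4a. Ring A then comes from an aryl methyl ketoxime and a three-carbon alkyne: the ketone methyl becomes the C1 methyl and the alkyne methyl the C3 methyl. Bromine and oxygen are already in place on the benzene ring, so no substitution of the finished isoquinoline is needed. The demands are C–H activation at the only free ortho position and insertion of 8 with its methyl carbon next to nitrogen.

**7 to 6 to 5.** The C=N bond and the O–CH2Ph bond are cut, leaving commercial 5. The benzyl ether must be in place before the oxime so that the phenol does not interfere with the cationic metal catalyst.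

## Other disconnections considered

**Alternative 1:** The cut runs through ring C at C1'–C2' and leads back to keto aldehyde A2, 4-{2-isopropoxy-6-[(8-isopropoxy-1,3-dimethylisoquinolin-7-yl)carbonyl]phenyl}-4-oxobutanal. In the forward step a chiral pyrrolidine-type secondary amine carrying a tetrazole condenses with the aldehyde of A2. The enamine carbon (future C2') adds to the diaryl ketone carbon (C1'), water is lost and the C4' ketone enolises, closing and aromatising ring C as hydroxy naphthaldehyde A1 with the axis set by the catalyst.
- In its favour: the axis would be formed enantioselectively. On this point the alternative is better than the chosen plan, which loses half of the material in a resolution. It also needs no metal and no transmetalation of a hindered boronate.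
- Against it here: the electrophile is a diaryl ketone flanked by ortho substituents on both sides, next to a basic nitrogen that can buffer the acidic tetrazole. The γ-keto aldehyde chain of A2 can condense with itself. A1 is still several operations from the target: O-methylation at C4', reduction of the formyl group to methyl, and cleavage of two isopropyl ethers with BCl3. A2 itself needs a multistep assembly.
- Comparison: both plans make the hindered axis in the key step, this one by closing a ring and the chosen one by closing none. The mechanisms are an enamine aldol condensation versus an organopalladium cascade. On step economy the chosen plan is clearly shorter; on stereocontrol the alternative is superior.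

**Alternative 2:** The cut runs through ring B at C4a–C5 and C8–C8a. CsF releases 2,6-dimethyl-3,4-pyridyne A5 from silyl triflate A4, and A5 undergoes a Diels–Alder reaction with the acetoxy diene A6, (1Z)-2-[5-(benzyloxy)-4-methoxy-2-methylnaphthalen-1-yl]buta-1,3-dien-1-yl acetate, to give the 5,8-dihydroisoquinolinyl acetate A3.
- In its favour: the C7–C1' bond exists before ring B is aromatic, as an alkenyl–aryl bond, so no biaryl coupling with three ortho substituents is needed. On this point it is better than the chosen plan. The conditions are mild and the route is convergent.
- Against it here: A5 carries no polarising substituent, and the acetoxy terminus of A6 must bond to the aryne carbon next to a methyl group, so the orientation of addition is not controlled. A3 must lose two hydrogens to keep the C8 oxygen, but it can aromatise more easily by 1,4-loss of acetic acid, which would remove that oxygen. The naphthalene of A6 must already carry the C2' methyl, so the problem of the trisubstituted naphthalene is only moved into a longer fragment synthesis.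
- Comparison: the axis is racemic here too, so on stereocontrol the two plans are equal and both end in a resolution. The cycloaddition is mechanistically simpler than the three-component palladium cascade, but its regiochemistry and oxidation level are less secure. In steps, with A4 and A6 each several steps from commercial material, it is longer.

**Alternative 3:** The cut removes C2' (bonds C1'–C2' and C2'–C3') and returns ring C to the five-membered ring of aryl indene A8, 8-(benzyloxy)-7-[7-(benzyloxy)-1-methoxy-1H-inden-3-yl]-1,3-dimethylisoquinoline. Thermolysis of Br3CCO2Na delivers a CBr2 unit to the C2=C3 bond of A8. The gem-dibromocyclopropane A9 opens with loss of bromide and of the proton on the methoxy-bearing carbon, giving the 2'-bromonaphthalene A7.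
- In its favour: the aryl–C1' bond is made on a five-membered ring, where it is less hindered. The bromine lands exactly at C2' and can become methyl by cross-coupling, or other groups, which is better for analogue work. Both phenols travel as benzyl ethers and fall in one hydrogenolysis, which is equal to or better than the two deprotections of the chosen plan.
- Against it here: A8 is a 1-alkoxyindene in which a 1,5-hydrogen shift would move the double bond to the wrong place. The alkene is trisubstituted, conjugated and shielded by the ortho-benzyloxy isoquinolinyl group, and the electrophilic carbene can also be intercepted by the ring-A nitrogen. A separate C–C coupling is needed for the methyl group.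
- Comparison: the axis is racemic as in the chosen plan, so the two are equal on this point. The carbene insertion needs no palladium in the ring-forming step. On step economy it is longer (synthesis of A8, ring expansion, methylation, hydrogenolysis, resolution), whereas the chosen plan puts the methyl and the axis in place in one step.

Key step: step 8

## Route

Step 1
Reactants: 1 naphthalene-1,8-diol
Product: 2 8-methoxynaphthalen-1-ol
Conditions: MeI (1.05 equiv), K2CO3 (1.1 equiv), acetone, reflux, N2
Reagents that add atoms: iodomethane, CI
Why: Williamson ether synthesis; after the first alkylation the remaining hydroxyl is held in a peri hydrogen bond to the new methoxy oxygen and is much less acidic, so monoalkylation should prevail.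

Step 2
Reactants: 2 8-methoxynaphthalen-1-ol
Product: 3 8-methoxynaphthalen-1-yl 4-methylbenzenesulfonate
Conditions: TsCl (1.3 equiv), Et3N (2 equiv), DMAP (0.1 equiv), CH2Cl2, 0 °C to rt
Reagents that add atoms: 4-methylbenzenesulfonyl chloride, Cc1ccc(S(=O)(=O)Cl)cc1
Why: O-sulfonylation of a phenol under nucleophilic catalysis by DMAP; the sulfonate masks the phenol and deactivates ring D for the next step.

Step 3
Reactants: 3 8-methoxynaphthalen-1-yl 4-methylbenzenesulfonate
Product: 4 5-iodo-8-methoxynaphthalen-1-yl 4-methylbenzenesulfonate
Conditions: NIS (1.05 equiv), TFA (0.2 equiv), MeCN, rt, dark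
Reagents that add atoms: N-iodosuccinimide, O=C1CCC(=O)N1I
Why: Electrophilic aromatic iodination; the methoxy ring is the activated one, and attack at the alpha position para to methoxy (C5) is favoured over the beta position ortho to it (C7), which the in-plane O-methyl group also shields.

Step 4
Reactants: 5 1-(3-bromo-2-hydroxyphenyl)ethan-1-one
Product: 6 1-[2-(benzyloxy)-3-bromophenyl]ethan-1-one
Conditions: BnBr (1.2 equiv), K2CO3 (2 equiv), DMF, 60 °C
Reagents that add atoms: benzyl bromide, BrCc1ccccc1
Why: Williamson ether synthesis on a chelated ortho-acyl phenol, for which a polar aprotic solvent and gentle heating are the usual remedy.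

Step 5
Reactants: 6 1-[2-(benzyloxy)-3-bromophenyl]ethan-1-one
Product: 7 (1E)-1-[2-(benzyloxy)-3-bromophenyl]ethan-1-one oxime
Conditions: NH2OH·HCl (2 equiv), NaOAc (2.5 equiv), EtOH/H2O, reflux
Reagents that add atoms: hydroxylamine hydrochloride, Cl.NO
Why: Oxime condensation; the E isomer (hydroxyl anti to the aryl group) is the thermodynamically favoured one and is the geometry that places the nitrogen lone pair towards the ring for the next step.

Step 6
Reactants: 7 (1E)-1-[2-(benzyloxy)-3-bromophenyl]ethan-1-one oxime, 8 propyne
Product: 9 8-(benzyloxy)-7-bromo-1,3-dimethylisoquinoline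
Conditions: Cp*Co(CO)I2 (10 mol %), AgSbF6 (20 mol %), NaOAc (20 mol %), propyne (3 equiv), CF3CH2OH, 80 °C, sealed tube
Reagents that add atoms: none
Why: Oxime-directed C–H/N–O annulation with an alkyne under catalysis by a cationic Cp* complex of trivalent cobalt; the metal is guided to the only free ortho C–H, 8 inserts with the aryl carbon bonding to the unsubstituted alkyne carbon, and C–N bond formation with N–O cleavage (internal oxidant, water lost) puts the methyl on C3. The aryl bromide is inert to this catalyst.

Step 7
Reactants: 9 8-(benzyloxy)-7-bromo-1,3-dimethylisoquinoline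
Product: 10 8-(benzyloxy)-1,3-dimethyl-7-(4,4,5,5-tetramethyl-1,3,2-dioxaborolan-2-yl)isoquinoline
Conditions: B2pin2 (1.5 equiv), PdCl2(dppf) (5 mol %), KOAc (3 equiv), 1,4-dioxane, 90 °C
Reagents that add atoms: bis(pinacolato)diboron, CC1(C)OB(OC1(C)C)B1OC(C)(C)C(C)(C)O1
Why: Miyaura borylation of an aryl bromide; the weak base KOAc promotes transmetalation with the diboron reagent without setting off Suzuki coupling of the product.

Step 8
Reactants: 4 5-iodo-8-methoxynaphthalen-1-yl 4-methylbenzenesulfonate, 11 methyl 4-methylbenzenesulfonate, 10 8-(benzyloxy)-1,3-dimethyl-7-(4,4,5,5-tetramethyl-1,3,2-dioxaborolan-2-yl)isoquinoline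
Product: 12 5-[8-(benzyloxy)-1,3-dimethylisoquinolin-7-yl]-8-methoxy-6-methylnaphthalen-1-yl 4-methylbenzenesulfonate (racemic axis)
Conditions: Pd(OAc)2 (10 mol %), P(2-furyl)3 (25 mol %), norbornene (1.5 equiv), K2CO3 (3 equiv), H2O (5 equiv), 11 (2 equiv, in portions), 10 (1.5 equiv), MeCN, 80 °C, argon
Reagents that add atoms: none
Why: Catellani reaction (palladium/norbornene catalysis) with ortho C–H methylation and Suzuki–Miyaura ipso termination, the closest known type being ortho-alkylation/arylation of 1-iodonaphthalenes. Zerovalent palladium inserts into the C5–I bond of 4 (the aryl sulfonate C–O bond is inert to this phosphine/palladium system), norbornene undergoes exo carbopalladation, and the divalent palladium centre then palladates C6–H, the only ortho C–H, to a five-membered aryl–norbornyl palladacycle; the peri C4–H would require a six-membered ring and should not compete. The electron-rich palladacycle attacks the methyl carbon of 11 (SN2-type oxidative addition) to give a methyl complex of tetravalent palladium, and reductive elimination forms the C6–CH3 bond (C2'–CH3 of the target). With methyl on one side and the ring fusion on the other, the norbornyl unit is expelled by beta-carbon elimination, leaving a doubly ortho-flanked aryl complex of divalent palladium. This complex transmetalates with 10 under carbonate/water activation, and reductive elimination forms the C5–C7 bond (the C1'–C7 axis). No ring is closed and no stereocentre is formed; the axis arises racemic because no chiral element is present. The needed selectivity is methylation before arylation: norbornene insertion and cyclopalladation are fast intramolecular events while transmetalation with the ortho-benzyloxy boronate is slow, and the fused ring acts as the second ortho substituent that allows norbornene to leave only after methylation. The C1 and C3 methyl groups shield the isoquinoline nitrogen, which should hold back its quaternisation by 11 and its binding to palladium.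

Step 9
Reactants: 12 5-[8-(benzyloxy)-1,3-dimethylisoquinolin-7-yl]-8-methoxy-6-methylnaphthalen-1-yl 4-methylbenzenesulfonate (racemic axis)
Product: 13 5-[8-(benzyloxy)-1,3-dimethylisoquinolin-7-yl]-8-methoxy-6-methylnaphthalen-1-ol (racemic axis)
Conditions: KOH (10 equiv), EtOH/H2O 4:1, reflux, argon; then aq NH4Cl
Reagents that add atoms: none
Why: Saponification of an aryl sulfonate by hydroxide attack at sulfur, with the naphtholate as leaving group; benzyl and methyl ethers are inert to base, and aqueous ethanol is used instead of methanol so that no methyl sulfonate capable of O- or N-methylation forms in the flask.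

Step 10
Reactants: 13 5-[8-(benzyloxy)-1,3-dimethylisoquinolin-7-yl]-8-methoxy-6-methylnaphthalen-1-ol (racemic axis)
Product: 14 7-(5-hydroxy-4-methoxy-2-methylnaphthalen-1-yl)-1,3-dimethylisoquinolin-8-ol (racemic axis)
Conditions: H2 (1 atm), Pd/C (10 wt %), MeOH/EtOAc, rt
Reagents that add atoms: none
Why: Hydrogenolysis of an aryl benzyl ether; under neutral conditions at ambient pressure the isoquinoline ring and the methyl ether should remain untouched.

Step 11
Reactants: 14 7-(5-hydroxy-4-methoxy-2-methylnaphthalen-1-yl)-1,3-dimethylisoquinolin-8-ol (racemic axis)
Product: 15 ent-dioncophylleine A, (M)-7-(5-hydroxy-4-methoxy-2-methylnaphthalen-1-yl)-1,3-dimethylisoquinolin-8-ol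
Conditions: preparative HPLC, cellulose tris(3,5-dimethylphenylcarbamate) on silica (Chiralcel OD-H), n-hexane/i-PrOH/Et2NH, rt
Reagents that add atoms: none
Why: Resolution of enantiomers by chromatography on a chiral stationary phase; no bond is formed, the M atropisomer is selected by the phase and assigned by circular dichroism, and three ortho substituents at the axis should prevent racemisation at room temperature.

## Compound list

1 | naphthalene-1,8-diol | Oc1cccc2cccc(O)c12 | starting material
2 | 8-methoxynaphthalen-1-ol | COc1cccc2cccc(O)c12 | intermediate
3 | 8-methoxynaphthalen-1-yl 4-methylbenzenesulfonate | COc1cccc2cccc(OS(=O)(=O)c3ccc(C)cc3)c12 | intermediate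
4 | 5-iodo-8-methoxynaphthalen-1-yl 4-methylbenzenesulfonate | COc1ccc(I)c2cccc(OS(=O)(=O)c3ccc(C)cc3)c12 | intermediate
5 | 1-(3-bromo-2-hydroxyphenyl)ethan-1-one | CC(=O)c1cccc(Br)c1O | starting material
6 | 1-[2-(benzyloxy)-3-bromophenyl]ethan-1-one | CC(=O)c1cccc(Br)c1OCc1ccccc1 | intermediate
7 | (1E)-1-[2-(benzyloxy)-3-bromophenyl]ethan-1-one oxime | O/N=C(C)/c1cccc(Br)c1OCc1ccccc1 | intermediate
8 | propyne | CC#C | starting material
9 | 8-(benzyloxy)-7-bromo-1,3-dimethylisoquinoline | Cc1cc2ccc(Br)c(OCc3ccccc3)c2c(C)n1 | intermediate
10 | 8-(benzyloxy)-1,3-dimethyl-7-(4,4,5,5-tetramethyl-1,3,2-dioxaborolan-2-yl)isoquinoline | Cc1cc2ccc(B3OC(C)(C)C(C)(C)O3)c(OCc3ccccc3)c2c(C)n1 | intermediate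
11 | methyl 4-methylbenzenesulfonate | COS(=O)(=O)c1ccc(C)cc1 | starting material
12 | 5-[8-(benzyloxy)-1,3-dimethylisoquinolin-7-yl]-8-methoxy-6-methylnaphthalen-1-yl 4-methylbenzenesulfonate (racemic axis) | COc1cc(C)c(-c2ccc3cc(C)nc(C)c3c2OCc2ccccc2)c2cccc(OS(=O)(=O)c3ccc(C)cc3)c12 | intermediate
13 | 5-[8-(benzyloxy)-1,3-dimethylisoquinolin-7-yl]-8-methoxy-6-methylnaphthalen-1-ol (racemic axis) | COc1cc(C)c(-c2ccc3cc(C)nc(C)c3c2OCc2ccccc2)c2cccc(O)c12 | intermediate
14 | 7-(5-hydroxy-4-methoxy-2-methylnaphthalen-1-yl)-1,3-dimethylisoquinolin-8-ol (racemic axis) | COc1cc(C)c(-c2ccc3cc(C)nc(C)c3c2O)c2cccc(O)c12 | intermediate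
15 | ent-dioncophylleine A, (M)-7-(5-hydroxy-4-methoxy-2-methylnaphthalen-1-yl)-1,3-dimethylisoquinolin-8-ol (axis not encoded in the string) | COc1cc(C)c(-c2ccc3cc(C)nc(C)c3c2O)c2cccc(O)c12 | target

## Step count and least certain steps

Total: 11 steps. Longest linear sequence: 8 steps (steps 4 to 11, from 5); the naphthalene branch adds 3 steps before the convergence in step 8.

**Step 8 (key step).** Three processes are most likely to go wrong.
- Transmetalation of the hindered ortho-benzyloxy boronate may lag, so that the methylated aryl–palladium species is reduced at the ipso carbon or the boronate is protodeboronated.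
- If oxidative addition of the methyl sulfonate is slow, coupling may occur before methylation, or the palladacycle may close to a norbornene-fused four-membered ring.
- The isoquinoline nitrogen may be quaternised by the methyl sulfonate over the reaction time. Adding 11 in portions, or using the weaker methyl donor trimethyl phosphate, should limit this.

Fallback (sets out from 4, returns at 12): the two bond formations are uncoupled. 4 is methylated with 11 under the same Pd(OAc)2/P(2-furyl)3/norbornene/K2CO3 system but with isopropanol as hydride donor for the ipso position, giving 8-methoxy-6-methylnaphthalen-1-yl 4-methylbenzenesulfonate F1. Iodination with NIS/TFA para to methoxy, now also ortho to methyl, gives 5-iodo-8-methoxy-6-methylnaphthalen-1-yl 4-methylbenzenesulfonate F2. F2 is joined to 10 by a Suzuki–Miyaura coupling for hindered biaryls (Pd(OAc)2, SPhos, K3PO4, toluene/H2O, 100 °C) to give 12.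

**Step 6.** Propyne may insert with the reverse orientation (methyl on C4), the terminal alkyne may oligomerise at the cationic cobalt centre, or C–H metalation may be slow because the ortho benzyloxy group twists the oxime out of the ring plane.

Fallback (sets out from 6, returns at 9): the ring is closed by nitrogen attack on a pre-installed alkyne instead of by C–H annulation.
- 6 is condensed with MeONH2·HCl/pyridine to (1E)-1-[2-(benzyloxy)-3-bromophenyl]ethan-1-one O-methyloxime F3.
- Oxime-ether-directed ortho C–H iodination (Pd(OAc)2, NIS, AcOH, 100 °C) gives (1E)-1-[2-(benzyloxy)-3-bromo-6-iodophenyl]ethan-1-one O-methyloxime F4.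
- Sonogashira coupling at the C–I bond with 8 (PdCl2(PPh3)2, CuI, Et3N, rt; the C–Br bond is slower) gives (1E)-1-[2-(benzyloxy)-3-bromo-6-(prop-1-yn-1-yl)phenyl]ethan-1-one O-methyloxime F5.
- AgOTf in DMF at 100 °C activates the alkyne for 6-endo attack by nitrogen; the N-methoxy isoquinolinium so formed loses formaldehyde and gives 9.

**Step 9.** Cleavage of the S–O bond at the hindered peri position may be slow. The forcing base then needed exposes the electron-rich naphtholate to oxidation, or to O-alkylation by alkyl sulfonate formed from the alcohol solvent.

Fallback (sets out from 4, returns at 14): the sulfonate is removed from the robust small iodide and the oxygen then travels as a benzyl ether.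
- 4 with KOH in EtOH/H2O at reflux gives 5-iodo-8-methoxynaphthalen-1-ol F6.
- BnBr/K2CO3 in DMF gives 8-(benzyloxy)-4-iodo-1-methoxynaphthalene F7.
- The reaction of step 8, applied to F7 with 11 and 10, gives 8-(benzyloxy)-7-[5-(benzyloxy)-4-methoxy-2-methylnaphthalen-1-yl]-1,3-dimethylisoquinoline F8.
- One hydrogenolysis (H2, Pd/C) removes both benzyl groups to give 14.

**Step 11.** The two atropisomers may not separate well enough on the chiral phase, or the loading may be limited by the low solubility of the amphoteric bis-phenol.

Fallback (sets out from 13, returns at 15): resolution through covalent diastereomers one stage earlier.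
- 13 is acylated at its one free hydroxyl with (1R,2S,5R)-menthyl chloroformate (Et3N, DMAP, CH2Cl2). The two diastereomeric carbonates are separated on ordinary silica or by crystallisation, and the one with the required axis is (1R,2S,5R)-menthyl (M)-5-[8-(benzyloxy)-1,3-dimethylisoquinolin-7-yl]-8-methoxy-6-methylnaphthalen-1-yl carbonate F9.
- KOH in MeOH/THF at rt releases (M)-5-[8-(benzyloxy)-1,3-dimethylisoquinolin-7-yl]-8-methoxy-6-methylnaphthalen-1-ol F10.
- Hydrogenolysis (H2, Pd/C, rt) gives 15 without risk to the axis.

## Further compounds

F1 | step 8 | 8-methoxy-6-methylnaphthalen-1-yl 4-methylbenzenesulfonate | COc1cc(C)cc2cccc(OS(=O)(=O)c3ccc(C)cc3)c12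
F2 | step 8 | 5-iodo-8-methoxy-6-methylnaphthalen-1-yl 4-methylbenzenesulfonate | COc1cc(C)c(I)c2cccc(OS(=O)(=O)c3ccc(C)cc3)c12
F3 | step 6 | (1E)-1-[2-(benzyloxy)-3-bromophenyl]ethan-1-one O-methyloxime | CO/N=C(C)/c1cccc(Br)c1OCc1ccccc1
F4 | step 6 | (1E)-1-[2-(benzyloxy)-3-bromo-6-iodophenyl]ethan-1-one O-methyloxime | CO/N=C(C)/c1c(I)ccc(Br)c1OCc1ccccc1
F5 | step 6 | (1E)-1-[2-(benzyloxy)-3-bromo-6-(prop-1-yn-1-yl)phenyl]ethan-1-one O-methyloxime | CO/N=C(C)/c1c(C#CC)ccc(Br)c1OCc1ccccc1
F6 | step 9 | 5-iodo-8-methoxynaphthalen-1-ol | COc1ccc(I)c2cccc(O)c12
F7 | step 9 | 8-(benzyloxy)-4-iodo-1-methoxynaphthalene | COc1ccc(I)c2cccc(OCc3ccccc3)c12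
F8 | step 9 | 8-(benzyloxy)-7-[5-(benzyloxy)-4-methoxy-2-methylnaphthalen-1-yl]-1,3-dimethylisoquinoline (racemic axis) | COc1cc(C)c(-c2ccc3cc(C)nc(C)c3c2OCc2ccccc2)c2cccc(OCc3ccccc3)c12
F9 | step 11 | (1R,2S,5R)-menthyl (M)-5-[8-(benzyloxy)-1,3-dimethylisoquinolin-7-yl]-8-methoxy-6-methylnaphthalen-1-yl carbonate (axis not encoded in the string) | C[C@@H]1CC[C@H]([C@@H](C1)OC(=O)Oc1cccc2c(-c3ccc4cc(C)nc(C)c4c3OCc3ccccc3)c(C)cc(OC)c12)C(C)C
F10 | step 11 | (M)-5-[8-(benzyloxy)-1,3-dimethylisoquinolin-7-yl]-8-methoxy-6-methylnaphthalen-1-ol (axis not encoded in the string) | COc1cc(C)c(-c2ccc3cc(C)nc(C)c3c2OCc2ccccc2)c2cccc(O)c12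
A1 | alternative 1 | 4-hydroxy-5-isopropoxy-1-(8-isopropoxy-1,3-dimethylisoquinolin-7-yl)naphthalene-2-carbaldehyde (one atropisomer, axis not encoded in the string) | O=Cc1cc(O)c2c(OC(C)C)cccc2c1-c1ccc2cc(C)nc(C)c2c1OC(C)C
A2 | alternative 1 | 4-{2-isopropoxy-6-[(8-isopropoxy-1,3-dimethylisoquinolin-7-yl)carbonyl]phenyl}-4-oxobutanal | O=CCCC(=O)c1c(OC(C)C)cccc1C(=O)c1ccc2cc(C)nc(C)c2c1OC(C)C
A3 | alternative 2 | 7-[5-(benzyloxy)-4-methoxy-2-methylnaphthalen-1-yl]-1,3-dimethyl-5,8-dihydroisoquinolin-8-yl acetate (racemic) | CC(=O)OC1C(c2c(C)cc(OC)c3c(OCc4ccccc4)cccc23)=CCc2cc(C)nc(C)c12
A4 | alternative 2 | 2,6-dimethyl-3-(trimethylsilyl)pyridin-4-yl trifluoromethanesulfonate | Cc1cc(OS(=O)(=O)C(F)(F)F)c([Si](C)(C)C)c(C)n1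
A5 | alternative 2 | 2,6-dimethyl-3,4-didehydropyridine (2,6-dimethyl-3,4-pyridyne) | CC1=NC(C)=CC#C1
A6 | alternative 2 | (1Z)-2-[5-(benzyloxy)-4-methoxy-2-methylnaphthalen-1-yl]buta-1,3-dien-1-yl acetate | CC(=O)O/C=C(/C=C)c1c(C)cc(OC)c2c(OCc3ccccc3)cccc12
A7 | alternative 3 | 8-(benzyloxy)-7-[5-(benzyloxy)-2-bromo-4-methoxynaphthalen-1-yl]-1,3-dimethylisoquinoline (racemic axis) | COc1cc(Br)c(-c2ccc3cc(C)nc(C)c3c2OCc2ccccc2)c2cccc(OCc3ccccc3)c12
A8 | alternative 3 | 8-(benzyloxy)-7-[7-(benzyloxy)-1-methoxy-1H-inden-3-yl]-1,3-dimethylisoquinoline (racemic) | COC1C=C(c2ccc3cc(C)nc(C)c3c2OCc2ccccc2)c2cccc(OCc3ccccc3)c12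
A9 | alternative 3 | gem-dibromocyclopropane formed by addition of CBr2 across C2=C3 of A8 (racemic, cis ring fusion, configuration at the methoxy carbon open) | COC1C2C(Br)(Br)C2(c2ccc3cc(C)nc(C)c3c2OCc2ccccc2)c2cccc(OCc3ccccc3)c21
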